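1. The target is epicatechin-(4β→8)-epigallocatechin 3-O-gallate-(4β→8)-epicatechin-(4β→8)-catechin (units 1 to 4). The retrosynthesis cuts the three C4–C8 interflavan bonds (1/2, then 2/3, then 3/4), the gallate ester, and then, inside unit 3, the O1–C8a and C4–C4a bonds of ring C.
2. Units 1, 2 and 4 come from (−)-epicatechin, (−)-epigallocatechin (acylated with tri-O-benzylgallic acid) and (+)-catechin. Unit 3 is built from an acyclic O1–C2–C3–C4 chain made by an Evans syn glycolate aldol.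
3. Key event: fluoride releases the C2 alkoxide and 3,5-bis(benzyloxy)benzyne together; O1 adds to C8a and the C4a carbanion closes on the C4 aldehyde. Ring C of unit 3 forms with C4 at the carbinol level that the next coupling needs.
4. Enabling feature: ring A of unit 3 is oxygenated at C5 and C7, so its C4a–C8a edge can be an aryne polarised by the C5 oxygen (O1 to C8a, charge to C4a). O1 and C4 are 1,4-related on the chain, so the closure is six-membered.
5. Forward order: ring C of unit 3 (step 9), then the 3/4, 2/3 and 1/2 bonds, each by capture of a C4 cation at C8 of the growing nucleophile, then one hydrogenolysis of all 21 benzyl ethers.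
6. Stereochemistry: C2/C3 of units 1, 2 and 4 come from the natural products; C2/C3 of unit 3 from the auxiliary (syn aldol becomes 2,3-cis); every C4 from attack on the cation anti to the C3 oxygen substituent and the C2 aryl group (4β).

Key step: step 9

Remark: flavan atoms carry the usual numbers (O1, C2, C3, C4, C4a, C5–C8, C8a) and rings the usual letters A, B, C. The carbinol centre C4 of the chroman-4-ol made in step 9 is expected as a mixture of epimers; both give the same cation in step 11, so its SMILES carries no descriptor at C4. Each C4 cation is written as the ion pair present in its flask: with the hydroquinone monoanion after hydride transfer to DDQ, with triflate under TMSOTf.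

Step 1
Reactants: 1 3,5-bis(benzyloxy)phenol
Product: 2 3,5-bis(benzyloxy)phenyl N-isopropylcarbamate
Conditions: i-PrNCO, Et3N (cat.), CH2Cl2, rt
Reagents that add atoms: isopropyl isocyanate, CC(C)N=C=O
Why: amine-catalysed addition of a phenol to an isocyanate (carbamoylation) installs the directing group for ortho-metalation and is later removable under mild base.

Step 2
Reactants: 2 3,5-bis(benzyloxy)phenyl N-isopropylcarbamate
Product: 6 3,5-bis(benzyloxy)-2-(trimethylsilyl)phenyl N-isopropylcarbamate, via N-silyl carbamate 3 (not isolated), via aryllithium 4 (not isolated), via doubly silylated carbamate 5 (not isolated)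
Conditions: TBSOTf, TMEDA, Et2O, 0 °C → rt; n-BuLi, TMEDA, −78 °C; TMSCl, −78 °C → rt; aq. NaHSO4
Reagents that add atoms: chlorotrimethylsilane, C[Si](C)(C)Cl
Why: directed ortho-metalation of the N-silylated carbamate should occur at C2, the position flanked by the carbamate and a benzyloxy group (both ortho positions are equivalent), and silyl quench followed by acidic work-up returns the N–H carbamate.

Step 3
Reactants: 6 3,5-bis(benzyloxy)-2-(trimethylsilyl)phenyl N-isopropylcarbamate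
Product: 8 3,5-bis(benzyloxy)-2-(trimethylsilyl)phenyl trifluoromethanesulfonate, via silylphenol 7 (not isolated)
Conditions: DBU, Et2NH, MeCN, 40 °C; then PhNTf2, rt
Reagents that add atoms: N-phenylbis(trifluoromethanesulfonimide), O=S(=O)(N(c1ccccc1)S(=O)(=O)C(F)(F)F)C(F)(F)F
Why: base-induced E1cB cleavage of the N–H carbamate (the isocyanate is scavenged by Et2NH) frees the phenoxide, which is triflated in the same flask to give the ortho-silylaryl triflate aryne precursor.

Step 4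
Reactants: 9 (S)-4-benzyloxazolidin-2-one; 10 (benzyloxy)acetyl chloride
Product: 12 (S)-4-benzyl-3-[(benzyloxy)acetyl]oxazolidin-2-one, via lithium oxazolidinide 11 (not isolated)
Conditions: n-BuLi, THF, −78 °C; then 10, −78 → 0 °C
Reagents that add atoms: none
Why: N-acylation of the lithiated oxazolidinone with an acid chloride loads the glycolate onto the Evans auxiliary, which is the purchased stereocentre of unit 3.

Step 5
Reactants: 12 (S)-4-benzyl-3-[(benzyloxy)acetyl]oxazolidin-2-one; 13 3,4-bis(benzyloxy)benzaldehyde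
Product: 16 (S)-4-benzyl-3-[(2S,3R)-2-(benzyloxy)-3-[3,4-bis(benzyloxy)phenyl]-3-hydroxypropanoyl]oxazolidin-2-one, via boron enolate 14 (not isolated), via boron aldolate 15 (not isolated)
Conditions: Bu2BOTf, Et3N, CH2Cl2, −78 → 0 °C; 13, −78 → 0 °C; pH 7 buffer, MeOH, H2O2, 0 °C
Reagents that add atoms: none
Why: Evans syn aldol through the Z boron enolate and a Zimmerman–Traxler chair, in which the benzyl group of the auxiliary shields one enolate face, should set the later C3 (benzyloxy-bearing) and C2 (aryl carbinol) of unit 3 as the syn (2S,3R) pair with the two oxygens already differentiated.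

Step 6
Reactants: 16 aldol adduct
Product: 17 (2S,3R)-2-(benzyloxy)-3-[3,4-bis(benzyloxy)phenyl]-3-hydroxy-N-methoxy-N-methylpropanamide
Conditions: MeNH(OMe)·HCl, AlMe3, CH2Cl2, −20 → 0 °C; aq. KNaC4H4O6
Reagents that add atoms: N,O-dimethylhydroxylamine hydrochloride, CNOC.Cl
Why: AlMe3-mediated transamidation of the β-hydroxy imide to the Weinreb amide is assisted by the free β-hydroxyl and releases the auxiliary without epimerisation.

Step 7
Reactants: 17 Weinreb amide
Product: 18 (2S,3R)-2-(benzyloxy)-3-[3,4-bis(benzyloxy)phenyl]-N-methoxy-N-methyl-3-(triethylsilyloxy)propanamide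
Conditions: TESCl, imidazole, DMF, 0 °C → rt
Reagents that add atoms: chlorotriethylsilane, CC[Si](CC)(CC)Cl
Why: silylation of the secondary benzylic alcohol masks O1 as a fluoride-labile ether that serves as a latent alkoxide in step 9.

Step 8
Reactants: 18 silylated Weinreb amide
Product: 20 (2S,3R)-2-(benzyloxy)-3-[3,4-bis(benzyloxy)phenyl]-3-(triethylsilyloxy)propanal, via aluminium hemiaminal 19 (not isolated)
Conditions: i-Bu2AlH, THF, −78 °C; aq. KNaC4H4O6
Reagents that add atoms: none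
Why: hydride reduction of a Weinreb amide stops at the chelated tetrahedral intermediate and gives the aldehyde on work-up, and the low temperature should keep the α-alkoxy centre from epimerising.

Step 9
Reactants: 20 (2S,3R)-2-(benzyloxy)-3-[3,4-bis(benzyloxy)phenyl]-3-(triethylsilyloxy)propanal; 8 3,5-bis(benzyloxy)-2-(trimethylsilyl)phenyl trifluoromethanesulfonate
Product: 24 (2R,3R)-3,5,7-tris(benzyloxy)-2-[3,4-bis(benzyloxy)phenyl]chroman-4-ol (2,3-cis; C4 epimers), via aryne 21 (not isolated), via caesium alkoxide 22 (not isolated), via aryl anion 23 (not isolated)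
Conditions: 8 (1.5 equiv), CsF, 18-crown-6, THF, 0 °C → rt; H2O
Reagents that add atoms: none
Why: Proposed new method: fluoride cleaves the Si–O bond of 20 to the alkoxide 22 and triggers 1,2-elimination of 8 to the aryne 21, and the closest known reaction type is the tandem O-arylation/carbonyl trapping of arynes by salicylaldehydes and salicylates (xanthenols and xanthones), carried over here to an aliphatic β-silyloxy aldehyde. O1 should add to the aryne carbon that becomes C8a, the one remote from the C5 benzyloxy group, because that oxygen distorts and polarises the triple bond so that the charge develops at C4a next to it, while the C7 benzyloxy group (para to C4a) has only a weak remote influence. The C4a carbanion 23 then attacks the aldehyde carbon C4 in a 6-exo-trig closure that completes ring C (O1, C2, C3, C4, C4a, C8a). C2 and C3 are not touched, so the syn relation from the aldol becomes the 2,3-cis (epicatechin) relation, and the new C4 carbinol centre is not controlled and need not be, since C4 is ionised in step 11. The step needs regioselective addition to the aryne (secured by the C5 oxygen), ring closure faster than proton quench of the carbanion (secured by releasing the alkoxide from a silyl ether so that no O–H is present) and capture of 22 before retro-aldol cleavage (helped by the excess of 8 and the gradual release of both partners by sparingly soluble CsF).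

Step 10
Reactants: 25 (+)-catechin
Product: 26 5,7,3',4'-tetra-O-benzyl-(+)-catechin
Conditions: BnBr, K2CO3, DMF, rt
Reagents that add atoms: benzyl bromide, BrCc1ccccc1
Why: Williamson etherification with a carbonate base alkylates the four phenols and leaves the less acidic aliphatic 3-hydroxyl free.

Step 11
Reactants: 24 chroman-4-ol of unit 3; 26 5,7,3',4'-tetra-O-benzyl-(+)-catechin
Product: 28 3,5,7,3',4'-penta-O-benzylepicatechin-(4β→8)-5,7,3',4'-tetra-O-benzylcatechin, via C4 cation triflate 27 (not isolated)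
Conditions: 26 (3 equiv), TMSOTf (cat.), 4 Å molecular sieves, CH2Cl2, −78 → −40 °C
Reagents that add atoms: none
Why: acid-catalysed ionisation of the benzylic C4–OH gives the ring A-stabilised cation 27, and Friedel–Crafts capture by C8 of 26 from the face anti to the C3 benzyloxy and C2 aryl groups should set C4 of unit 3 as 4β (3,4-trans), the excess of 26 suppressing self-condensation.

Step 12
Reactants: 29 (−)-epigallocatechin
Product: 30 5,7,3',4',5'-penta-O-benzyl-(−)-epigallocatechin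
Conditions: BnBr, K2CO3, degassed DMF, −10 °C → rt, argon
Reagents that add atoms: benzyl bromide, BrCc1ccccc1
Why: Williamson etherification with a carbonate base alkylates the five phenols and leaves the less acidic aliphatic 3-hydroxyl free, while exclusion of air protects the oxidation-prone pyrogallol ring until it is capped.

Step 13
Reactants: 30 5,7,3',4',5'-penta-O-benzyl-(−)-epigallocatechin; 31 3,4,5-tris(benzyloxy)benzoic acid
Product: 33 5,7,3',4',5'-penta-O-benzyl-(−)-epigallocatechin 3-O-[3,4,5-tris(benzyloxy)benzoate], via O-acylisourea 32 (not isolated)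
Conditions: DCC, DMAP (cat.), CH2Cl2, 0 °C → rt
Reagents that add atoms: none
Why: Steglich esterification, in which DMAP carries the acyl group from the O-acylisourea to the secondary 3-hydroxyl, installs the protected gallate by acylation at oxygen, so C2 and C3 keep their configuration.

Step 14
Reactants: 33 octa-O-benzyl epigallocatechin gallate
Product: 35 4β-(2-ethoxyethoxy) derivative of 33, via C4 cation hydroquinonate 34 (not isolated)
Conditions: DDQ, 2-ethoxyethanol, CH2Cl2, rt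
Reagents that add atoms: 2-ethoxyethanol, CCOCCO
Why: DDQ hydride abstraction at the ring C benzylic C4 (oxidative C–H alkoxylation of flavans) gives the cation as ion pair 34, which the alcohol should capture trans to the C3 ester.

Step 15
Reactants: 35 4β-(2-ethoxyethoxy) electrophile of unit 2; 28 unit 3–unit 4 dimer
Product: 37 octa-O-benzyl-epigallocatechin gallate-(4β→8)-penta-O-benzylepicatechin-(4β→8)-tetra-O-benzylcatechin, via C4 cation triflate 36 (not isolated)
Conditions: 28 (1.5 equiv), TMSOTf (cat.), CH2Cl2, −78 °C, slow addition of 35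
Reagents that add atoms: none
Why: Lewis-acid ionisation of the C4 ether gives the cation as its triflate ion pair 36, whose α face is covered by the C3 gallate, and Friedel–Crafts attack by C8 of the upper unit of 28, the most accessible ring A position, from the β face should give the 4β bond.

Step 16
Reactants: 38 (−)-epicatechin
Product: 39 5,7,3',4'-tetra-O-benzyl-(−)-epicatechin
Conditions: BnBr, K2CO3, DMF, rt
Reagents that add atoms: benzyl bromide, BrCc1ccccc1
Why: Williamson etherification of the four phenols, as in step 10.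

Step 17
Reactants: 39 5,7,3',4'-tetra-O-benzyl-(−)-epicatechin
Product: 41 5,7,3',4'-tetra-O-benzyl-4β-(2-ethoxyethoxy)epicatechin, via C4 cation hydroquinonate 40 (not isolated)
Conditions: DDQ, 2-ethoxyethanol, CH2Cl2, rt
Reagents that add atoms: 2-ethoxyethanol, CCOCCO
Why: DDQ-mediated benzylic C4 oxidation with alcohol capture trans to the C3 hydroxyl, a standard preparation of flavan C4 electrophiles.

Step 18
Reactants: 41 4β-(2-ethoxyethoxy) electrophile of unit 1; 37 protected trimer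
Product: 43 tetra-O-benzylepicatechin-(4β→8)-[octa-O-benzyl-epigallocatechin gallate]-(4β→8)-penta-O-benzylepicatechin-(4β→8)-tetra-O-benzylcatechin, via C4 cation triflate 42 (not isolated)
Conditions: 37 (1.5 equiv), TMSOTf (cat.), CH2Cl2, −78 °C, slow addition of 41
Reagents that add atoms: none
Why: the same Lewis-acid Friedel–Crafts flavan coupling, with the cation of ion pair 42 captured by C8 of the top unit of 37 anti to the C3 hydroxyl and C2 aryl group (4β).

Step 19
Reactants: 43 protected tetramer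
Product: 44 epicatechin-(4β→8)-epigallocatechin 3-O-gallate-(4β→8)-epicatechin-(4β→8)-catechin
Conditions: H2 (1 atm), Pd(OH)2/C, THF–MeOH–H2O, rt
Reagents that add atoms: none
Why: neutral catalytic hydrogenolysis should cleave all 21 benzyl ethers while the gallate ester, the acid-labile interflavan bonds and all stereocentres stay untouched.

Compound list

1 | 3,5-bis(benzyloxy)phenol | Oc1cc(OCc2ccccc2)cc(OCc2ccccc2)c1 | starting material
2 | 3,5-bis(benzyloxy)phenyl N-isopropylcarbamate | CC(C)NC(=O)Oc1cc(OCc2ccccc2)cc(OCc2ccccc2)c1 | intermediate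
3 | N-(tert-butyldimethylsilyl) derivative of 2 (not isolated) | CC(C)N([Si](C)(C)C(C)(C)C)C(=O)Oc1cc(OCc2ccccc2)cc(OCc2ccccc2)c1 | intermediate
4 | 2-lithio derivative of 3, lithium between carbamate and benzyloxy (not isolated) | CC(C)N([Si](C)(C)C(C)(C)C)C(=O)Oc1cc(OCc2ccccc2)cc(OCc2ccccc2)c1[Li] | intermediate
5 | 3,5-bis(benzyloxy)-2-(trimethylsilyl)phenyl N-(tert-butyldimethylsilyl)-N-isopropylcarbamate (not isolated) | CC(C)N([Si](C)(C)C(C)(C)C)C(=O)Oc1cc(OCc2ccccc2)cc(OCc2ccccc2)c1[Si](C)(C)C | intermediate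
6 | 3,5-bis(benzyloxy)-2-(trimethylsilyl)phenyl N-isopropylcarbamate | CC(C)NC(=O)Oc1cc(OCc2ccccc2)cc(OCc2ccccc2)c1[Si](C)(C)C | intermediate
7 | 3,5-bis(benzyloxy)-2-(trimethylsilyl)phenol (not isolated) | Oc1cc(OCc2ccccc2)cc(OCc2ccccc2)c1[Si](C)(C)C | intermediate
8 | 3,5-bis(benzyloxy)-2-(trimethylsilyl)phenyl trifluoromethanesulfonate | FC(F)(F)S(=O)(=O)Oc1cc(OCc2ccccc2)cc(OCc2ccccc2)c1[Si](C)(C)C | intermediate
9 | (S)-4-benzyloxazolidin-2-one | O=C1N[C@@H](Cc2ccccc2)CO1 | starting material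
10 | (benzyloxy)acetyl chloride | O=C(Cl)COCc1ccccc1 | starting material
11 | lithium salt of 9 (not isolated) | [Li+].O=C1[N-][C@@H](Cc2ccccc2)CO1 | intermediate
12 | (S)-4-benzyl-3-[(benzyloxy)acetyl]oxazolidin-2-one | O=C(COCc1ccccc1)N1C(=O)OC[C@@H]1Cc1ccccc1 | intermediate
13 | 3,4-bis(benzyloxy)benzaldehyde | O=Cc1ccc(OCc2ccccc2)c(OCc2ccccc2)c1 | starting material
14 | (Z)-dibutylboron enolate of 12 (not isolated) | CCCCB(CCCC)O/C(=C\OCc1ccccc1)N1C(=O)OC[C@@H]1Cc1ccccc1 | intermediate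
15 | dibutylboron aldolate of 16 (not isolated) | O=C([C@@H](OCc1ccccc1)[C@H](OB(CCCC)CCCC)c1ccc(OCc2ccccc2)c(OCc2ccccc2)c1)N1C(=O)OC[C@@H]1Cc1ccccc1 | intermediate
16 | (S)-4-benzyl-3-[(2S,3R)-2-(benzyloxy)-3-[3,4-bis(benzyloxy)phenyl]-3-hydroxypropanoyl]oxazolidin-2-one | O=C([C@@H](OCc1ccccc1)[C@H](O)c1ccc(OCc2ccccc2)c(OCc2ccccc2)c1)N1C(=O)OC[C@@H]1Cc1ccccc1 | intermediate
17 | (2S,3R)-2-(benzyloxy)-3-[3,4-bis(benzyloxy)phenyl]-3-hydroxy-N-methoxy-N-methylpropanamide | CON(C)C(=O)[C@@H](OCc1ccccc1)[C@H](O)c1ccc(OCc2ccccc2)c(OCc2ccccc2)c1 | intermediate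
18 | (2S,3R)-2-(benzyloxy)-3-[3,4-bis(benzyloxy)phenyl]-N-methoxy-N-methyl-3-(triethylsilyloxy)propanamide | CON(C)C(=O)[C@@H](OCc1ccccc1)[C@H](O[Si](CC)(CC)CC)c1ccc(OCc2ccccc2)c(OCc2ccccc2)c1 | intermediate
19 | O-diisobutylaluminium hemiaminal from 18 (not isolated) | CON(C)C(O[Al](CC(C)C)CC(C)C)[C@@H](OCc1ccccc1)[C@H](O[Si](CC)(CC)CC)c1ccc(OCc2ccccc2)c(OCc2ccccc2)c1 | intermediate
20 | (2S,3R)-2-(benzyloxy)-3-[3,4-bis(benzyloxy)phenyl]-3-(triethylsilyloxy)propanal | O=C[C@@H](OCc1ccccc1)[C@H](O[Si](CC)(CC)CC)c1ccc(OCc2ccccc2)c(OCc2ccccc2)c1 | intermediate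
21 | 3,5-bis(benzyloxy)benzyne, 1,2-didehydro-3,5-bis(benzyloxy)benzene (not isolated) | C1#CC(OCc2ccccc2)=CC(OCc2ccccc2)=C1 | intermediate
22 | caesium (1R,2S)-2-(benzyloxy)-1-[3,4-bis(benzyloxy)phenyl]-3-oxopropan-1-olate (not isolated) | [Cs+].[O-][C@H](c1ccc(OCc2ccccc2)c(OCc2ccccc2)c1)[C@H](OCc1ccccc1)C=O | intermediate
23 | aryl caesium formed by O-arylation of 22, carbanion at the later C4a between the ether carbon and a benzyloxy carbon (not isolated) | [Cs+].[c-]1c(O[C@H](c2ccc(OCc3ccccc3)c(OCc3ccccc3)c2)[C@H](OCc2ccccc2)C=O)cc(OCc2ccccc2)cc1OCc1ccccc1 | intermediate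
24 | (2R,3R)-3,5,7-tris(benzyloxy)-2-[3,4-bis(benzyloxy)phenyl]chroman-4-ol (2,3-cis; C4 epimers) | c1ccccc1COc1cc(OCc2ccccc2)c2c(c1)O[C@H](c1ccc(OCc3ccccc3)c(OCc3ccccc3)c1)[C@H](OCc1ccccc1)C2O | intermediate
25 | (+)-catechin, (2R,3S) | Oc1cc(O)c2c(c1)O[C@H](c1ccc(O)c(O)c1)[C@@H](O)C2 | starting material
26 | 5,7,3',4'-tetra-O-benzyl-(+)-catechin | c1ccccc1COc1cc(OCc2ccccc2)c2c(c1)O[C@H](c1ccc(OCc3ccccc3)c(OCc3ccccc3)c1)[C@@H](O)C2 | intermediate
27 | C4 cation of penta-O-benzylepicatechin as its triflate ion pair, from 24 (not isolated) | c1ccccc1COc1cc(OCc2ccccc2)c2c(c1)O[C@H](c1ccc(OCc3ccccc3)c(OCc3ccccc3)c1)[C@H](OCc1ccccc1)[CH+]2.[O-]S(=O)(=O)C(F)(F)F | intermediate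
28 | 3,5,7,3',4'-penta-O-benzylepicatechin-(4β→8)-5,7,3',4'-tetra-O-benzylcatechin | c1ccccc1COc1cc(OCc2ccccc2)c2c(c1)O[C@H](c1ccc(OCc3ccccc3)c(OCc3ccccc3)c1)[C@H](OCc1ccccc1)[C@H]2c1c(OCc2ccccc2)cc(OCc2ccccc2)c2c1O[C@H](c1ccc(OCc3ccccc3)c(OCc3ccccc3)c1)[C@@H](O)C2 | intermediate
29 | (−)-epigallocatechin, (2R,3R) | O[C@@H]1Cc2c(O)cc(O)cc2O[C@@H]1c1cc(O)c(O)c(O)c1 | starting material
30 | 5,7,3',4',5'-penta-O-benzyl-(−)-epigallocatechin | O[C@@H]1Cc2c(OCc3ccccc3)cc(OCc3ccccc3)cc2O[C@@H]1c1cc(OCc2ccccc2)c(OCc2ccccc2)c(OCc2ccccc2)c1 | intermediate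
31 | 3,4,5-tris(benzyloxy)benzoic acid | OC(=O)c1cc(OCc2ccccc2)c(OCc2ccccc2)c(OCc2ccccc2)c1 | starting material
32 | O-acylisourea from 31 and DCC (not isolated) | O=C(OC(=NC1CCCCC1)NC1CCCCC1)c1cc(OCc2ccccc2)c(OCc2ccccc2)c(OCc2ccccc2)c1 | intermediate
33 | 5,7,3',4',5'-penta-O-benzyl-(−)-epigallocatechin 3-O-[3,4,5-tris(benzyloxy)benzoate] | O=C(O[C@@H]1Cc2c(OCc3ccccc3)cc(OCc3ccccc3)cc2O[C@@H]1c1cc(OCc2ccccc2)c(OCc2ccccc2)c(OCc2ccccc2)c1)c1cc(OCc2ccccc2)c(OCc2ccccc2)c(OCc2ccccc2)c1 | intermediate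
34 | C4 cation of 33 as ion pair with 2,3-dichloro-5,6-dicyano-4-hydroxyphenolate (not isolated) | O=C(O[C@@H]1[CH+]c2c(OCc3ccccc3)cc(OCc3ccccc3)cc2O[C@@H]1c1cc(OCc2ccccc2)c(OCc2ccccc2)c(OCc2ccccc2)c1)c1cc(OCc2ccccc2)c(OCc2ccccc2)c(OCc2ccccc2)c1.[O-]c1c(Cl)c(Cl)c(O)c(C#N)c1C#N | intermediate
35 | 4β-(2-ethoxyethoxy) derivative of 33 (3,4-trans) | O=C(O[C@@H]1[C@@H](OCCOCC)c2c(OCc3ccccc3)cc(OCc3ccccc3)cc2O[C@@H]1c1cc(OCc2ccccc2)c(OCc2ccccc2)c(OCc2ccccc2)c1)c1cc(OCc2ccccc2)c(OCc2ccccc2)c(OCc2ccccc2)c1 | intermediate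
36 | C4 cation of 33 as its triflate ion pair, from 35 (not isolated) | O=C(O[C@@H]1[CH+]c2c(OCc3ccccc3)cc(OCc3ccccc3)cc2O[C@@H]1c1cc(OCc2ccccc2)c(OCc2ccccc2)c(OCc2ccccc2)c1)c1cc(OCc2ccccc2)c(OCc2ccccc2)c(OCc2ccccc2)c1.[O-]S(=O)(=O)C(F)(F)F | intermediate
37 | octa-O-benzyl-epigallocatechin gallate-(4β→8)-penta-O-benzylepicatechin-(4β→8)-tetra-O-benzylcatechin | O=C(O[C@@H]1[C@@H](c2c(OCc5ccccc5)cc(OCc5ccccc5)c3c2O[C@H](c2ccc(OCc5ccccc5)c(OCc5ccccc5)c2)[C@H](OCc5ccccc5)[C@H]3c2c(OCc5ccccc5)cc(OCc5ccccc5)c3c2O[C@H](c2ccc(OCc5ccccc5)c(OCc5ccccc5)c2)[C@@H](O)C3)c2c(OCc5ccccc5)cc(OCc5ccccc5)cc2O[C@@H]1c1cc(OCc5ccccc5)c(OCc5ccccc5)c(OCc5ccccc5)c1)c1cc(OCc5ccccc5)c(OCc5ccccc5)c(OCc5ccccc5)c1 | intermediate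
38 | (−)-epicatechin, (2R,3R) | Oc1cc(O)c2c(c1)O[C@H](c1ccc(O)c(O)c1)[C@H](O)C2 | starting material
39 | 5,7,3',4'-tetra-O-benzyl-(−)-epicatechin | c1ccccc1COc1cc(OCc2ccccc2)c2c(c1)O[C@H](c1ccc(OCc3ccccc3)c(OCc3ccccc3)c1)[C@H](O)C2 | intermediate
40 | C4 cation of 39 as ion pair with 2,3-dichloro-5,6-dicyano-4-hydroxyphenolate (not isolated) | c1ccccc1COc1cc(OCc2ccccc2)c2c(c1)O[C@H](c1ccc(OCc3ccccc3)c(OCc3ccccc3)c1)[C@H](O)[CH+]2.[O-]c1c(Cl)c(Cl)c(O)c(C#N)c1C#N | intermediate
41 | 5,7,3',4'-tetra-O-benzyl-4β-(2-ethoxyethoxy)epicatechin (3,4-trans) | c1ccccc1COc1cc(OCc2ccccc2)c2c(c1)O[C@H](c1ccc(OCc3ccccc3)c(OCc3ccccc3)c1)[C@H](O)[C@H]2OCCOCC | intermediate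
42 | C4 cation of 39 as its triflate ion pair, from 41 (not isolated) | c1ccccc1COc1cc(OCc2ccccc2)c2c(c1)O[C@H](c1ccc(OCc3ccccc3)c(OCc3ccccc3)c1)[C@H](O)[CH+]2.[O-]S(=O)(=O)C(F)(F)F | intermediate
43 | tetra-O-benzylepicatechin-(4β→8)-[octa-O-benzyl-epigallocatechin gallate]-(4β→8)-penta-O-benzylepicatechin-(4β→8)-tetra-O-benzylcatechin (21 benzyl ethers) | O=C(O[C@@H]1[C@@H](c2c(OCc5ccccc5)cc(OCc5ccccc5)c3c2O[C@H](c2ccc(OCc5ccccc5)c(OCc5ccccc5)c2)[C@H](OCc5ccccc5)[C@H]3c2c(OCc5ccccc5)cc(OCc5ccccc5)c3c2O[C@H](c2ccc(OCc5ccccc5)c(OCc5ccccc5)c2)[C@@H](O)C3)c2c(OCc5ccccc5)cc(OCc5ccccc5)c([C@H]3c4c(OCc5ccccc5)cc(OCc5ccccc5)cc4O[C@H](c4ccc(OCc5ccccc5)c(OCc5ccccc5)c4)[C@@H]3O)c2O[C@@H]1c1cc(OCc5ccccc5)c(OCc5ccccc5)c(OCc5ccccc5)c1)c1cc(OCc5ccccc5)c(OCc5ccccc5)c(OCc5ccccc5)c1 | intermediate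
44 | epicatechin-(4β→8)-epigallocatechin 3-O-gallate-(4β→8)-epicatechin-(4β→8)-catechin | O=C(O[C@@H]1[C@@H](c2c(O)cc(O)c3c2O[C@H](c2ccc(O)c(O)c2)[C@H](O)[C@H]3c2c(O)cc(O)c3c2O[C@H](c2ccc(O)c(O)c2)[C@@H](O)C3)c2c(O)cc(O)c([C@H]3c4c(O)cc(O)cc4O[C@H](c4ccc(O)c(O)c4)[C@@H]3O)c2O[C@@H]1c1cc(O)c(O)c(O)c1)c1cc(O)c(O)c(O)c1 | target

Step count and risks

Total step count: 19. Longest linear sequence: 10 steps (steps 4, 5, 6, 7, 8, 9, 11, 15, 18, 19).

Steps most likely to fail:

Step 9 (the proposed new method). What may go wrong: retro-aldol fragmentation of the free alkoxide before it meets the aryne; proton transfer to the C4a carbanion (from the α-C–H of the aldehyde or from traces of water) before ring closure, which would leave an open aryl ether; arylation of the product alkoxide by surplus aryne. The fallback forms the same two bonds in separate, known operations and sets out from aldehyde 20. 1,3,5-Trifluorobenzene would be treated with sodium benzyloxide (NaH, BnOH, DMF) to give 1,3-bis(benzyloxy)-5-fluorobenzene F1, which n-BuLi (THF, −78 °C) should metalate between fluorine and a benzyloxy group to give [2,4-bis(benzyloxy)-6-fluorophenyl]lithium F2. Addition of F2 to 20 at −78 °C forms the C4–C4a bond and gives the silyl-protected fluoroaryl carbinol F3. Bu4NF then removes the silyl group to give the fluoroaryl diol F4. KH with 18-crown-6 in DMF should close the O1–C8a bond by intramolecular nucleophilic aromatic substitution of fluoride by the C2 alkoxide (six-membered ring), and this rejoins the route at 24.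

Step 15. What may go wrong: attack at a C6 position or on the lower unit of the dimer instead of C8 of its upper unit; self-condensation of the electrophile through its own free C8; diversion of the gallate-covered cation to orthoester-type products. The fallback changes the order of assembly and sets out from 33 and 41. The monomer 33 would serve as the nucleophile toward 41 (TMSOTf, CH2Cl2, −78 °C), where only one unit offers a free C8, to give the protected unit 1–unit 2 dimer F5. DDQ with 2-ethoxyethanol should then oxidise the only ring C methylene (C4 of the gallate-bearing unit) to give the 4β-(2-ethoxyethoxy) dimer F6. Coupling of F6 with 28 (TMSOTf, CH2Cl2, −78 °C) joins two dimers and comes back to the route at 43.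

Step 18. What may go wrong: over-alkylation, because the electrophile carries its own nucleophilic C8 and can add to the product or to itself; low site selectivity among the free ring A positions of the trimer. The fallback caps C8 of unit 1 and sets out from 39. NBS (CH2Cl2, −78 °C → rt) should brominate C8 to give 8-bromo-5,7,3',4'-tetra-O-benzylepicatechin F7, and DDQ with 2-ethoxyethanol gives its 4β-(2-ethoxyethoxy) derivative F8, which can no longer act as a nucleophile. Coupling with 37 (TMSOTf, CH2Cl2, −78 °C) gives the 8-bromo protected tetramer F9. Hydrogenolysis (H2, Pd(OH)2/C, Et3N, THF–MeOH–H2O) removes the bromine together with the benzyl ethers and comes back to the route at 44.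

Further compounds

F1 | step 9 | 1,3-bis(benzyloxy)-5-fluorobenzene | Fc1cc(OCc2ccccc2)cc(OCc2ccccc2)c1
F2 | step 9 | [2,4-bis(benzyloxy)-6-fluorophenyl]lithium | [Li]c1c(F)cc(OCc2ccccc2)cc1OCc1ccccc1
F3 | step 9 | (2R,3R)-2-(benzyloxy)-1-[2,4-bis(benzyloxy)-6-fluorophenyl]-3-[3,4-bis(benzyloxy)phenyl]-3-(triethylsilyloxy)propan-1-ol (C1 epimers) | OC(c1c(F)cc(OCc2ccccc2)cc1OCc1ccccc1)[C@@H](OCc1ccccc1)[C@H](O[Si](CC)(CC)CC)c1ccc(OCc2ccccc2)c(OCc2ccccc2)c1
F4 | step 9 | (2S,3R)-2-(benzyloxy)-1-[2,4-bis(benzyloxy)-6-fluorophenyl]-3-[3,4-bis(benzyloxy)phenyl]propane-1,3-diol (C1 epimers) | OC(c1c(F)cc(OCc2ccccc2)cc1OCc1ccccc1)[C@@H](OCc1ccccc1)[C@H](O)c1ccc(OCc2ccccc2)c(OCc2ccccc2)c1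
F5 | step 15 | tetra-O-benzylepicatechin-(4β→8)-octa-O-benzyl-epigallocatechin gallate | O=C(O[C@@H]1Cc2c(OCc5ccccc5)cc(OCc5ccccc5)c([C@H]3c4c(OCc5ccccc5)cc(OCc5ccccc5)cc4O[C@H](c4ccc(OCc5ccccc5)c(OCc5ccccc5)c4)[C@@H]3O)c2O[C@@H]1c1cc(OCc5ccccc5)c(OCc5ccccc5)c(OCc5ccccc5)c1)c1cc(OCc5ccccc5)c(OCc5ccccc5)c(OCc5ccccc5)c1
F6 | step 15 | 4β-(2-ethoxyethoxy) derivative of F5 (on the gallate-bearing unit) | O=C(O[C@@H]1[C@@H](OCCOCC)c2c(OCc5ccccc5)cc(OCc5ccccc5)c([C@H]3c4c(OCc5ccccc5)cc(OCc5ccccc5)cc4O[C@H](c4ccc(OCc5ccccc5)c(OCc5ccccc5)c4)[C@@H]3O)c2O[C@@H]1c1cc(OCc5ccccc5)c(OCc5ccccc5)c(OCc5ccccc5)c1)c1cc(OCc5ccccc5)c(OCc5ccccc5)c(OCc5ccccc5)c1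
F7 | step 18 | 8-bromo-5,7,3',4'-tetra-O-benzyl-(−)-epicatechin | c1ccccc1COc1cc(OCc2ccccc2)c2c(c1Br)O[C@H](c1ccc(OCc3ccccc3)c(OCc3ccccc3)c1)[C@H](O)C2
F8 | step 18 | 8-bromo-5,7,3',4'-tetra-O-benzyl-4β-(2-ethoxyethoxy)epicatechin | c1ccccc1COc1cc(OCc2ccccc2)c2c(c1Br)O[C@H](c1ccc(OCc3ccccc3)c(OCc3ccccc3)c1)[C@H](O)[C@H]2OCCOCC
F9 | step 18 | 43 carrying bromine at C8 of unit 1 | O=C(O[C@@H]1[C@@H](c2c(OCc5ccccc5)cc(OCc5ccccc5)c3c2O[C@H](c2ccc(OCc5ccccc5)c(OCc5ccccc5)c2)[C@H](OCc5ccccc5)[C@H]3c2c(OCc5ccccc5)cc(OCc5ccccc5)c3c2O[C@H](c2ccc(OCc5ccccc5)c(OCc5ccccc5)c2)[C@@H](O)C3)c2c(OCc5ccccc5)cc(OCc5ccccc5)c([C@H]3c4c(OCc5ccccc5)cc(OCc5ccccc5)c(Br)c4O[C@H](c4ccc(OCc5ccccc5)c(OCc5ccccc5)c4)[C@@H]3O)c2O[C@@H]1c1cc(OCc5ccccc5)c(OCc5ccccc5)c(OCc5ccccc5)c1)c1cc(OCc5ccccc5)c(OCc5ccccc5)c(OCc5ccccc5)c1
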